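**Retrosynthetic overview**
1. Target acid 12 ⇐ ethyl ester 11 (saponification, last step).
2. 11 ⇐ saligenin 9 + trienoate 7: one catalytic enantioselective oxa-[4+2] (o-quinone methide 10 + the terminal 1,1-disubstituted alkene of 7) forms C4–C3 and O1–C2 and the only stereocentre (2R).
3. 7 ⇐ dienal 6 (Z-selective Still–Gennari olefination); 6 ⇐ dienol 4 (Claisen rearrangement, sets the 6E alkene); 4 ⇐ bromide 1 + methacrolein 2.
4. 9 ⇐ 4-methoxy-2-methylphenol 8 + formaldehyde.
5. Ring order: the benzene ring is bought with 8; the dihydropyran ring is the only ring built, in step 5.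

The target is (2Z,6E)-9-[(2R)-6-methoxy-2,8-dimethylchroman-2-yl]-2,6-dimethylnona-2,6-dienoic acid.

Assumption: the sense of induction of the new step 5 cannot be predicted with certainty; the route is written for whichever of the two equally accessible catalyst antipodes gives 2R. Alcohol 4 and ether 5 are racemic and their carbinol centre is erased in step 2.

**Step 1**
Reactants: 1 4-bromo-2-methylbut-1-ene; 2 methacrolein (2-methylprop-2-enal)
Product: 4 rac-2,6-dimethylhepta-1,6-dien-3-ol, via Grignard reagent 3 (not isolated)
Conditions: Mg, THF, 40 °C; then 2, −78 → 0 °C; sat. aq. NH4Cl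
Reagents that add atoms: magnesium, [Mg] (present in 3 only)
Why: Grignard formation from the homoallylic bromide followed by clean 1,2-addition to the unhindered enal carbonyl (Grignard addition); the carbinol centre is formed racemic and is destroyed in step 2.

**Step 2**
Reactants: 4 rac-2,6-dimethylhepta-1,6-dien-3-ol
Product: 6 (4E)-4,8-dimethylnona-4,8-dienal, via allyl vinyl ether 5 (not isolated)
Conditions: ethyl vinyl ether (solvent), Hg(OAc)2 (10 mol%), reflux; evaporate; PhMe, 130 °C, sealed tube
Reagents that add atoms: ethyl vinyl ether, C=COCC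
Why: Hg(II)-catalysed transvinylation gives the allyl vinyl ether, whose Claisen rearrangement through a chair transition state with the chain pseudo-equatorial delivers the (E)-trisubstituted alkene (typically ≥95:5) and erases the racemic centre.

**Step 3**
Reactants: 6 (4E)-4,8-dimethylnona-4,8-dienal
Product: 7 ethyl (2Z,6E)-2,6,10-trimethylundeca-2,6,10-trienoate
Conditions: (CF3CH2O)2P(O)CH(Me)CO2Et, KHMDS, 18-crown-6, THF, −78 °C
Reagents that add atoms: ethyl 2-[bis(2,2,2-trifluoroethoxy)phosphoryl]propanoate, CCOC(=O)C(C)P(=O)(OCC(F)(F)F)OCC(F)(F)F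
Why: Still–Gennari olefination: the electron-poor phosphonate anion with a crown-separated potassium ion eliminates rapidly from the kinetic adduct and gives the (Z)-2-methyl enoate (typically ≥15:1) without touching the other two alkenes.

**Step 4**
Reactants: 8 4-methoxy-2-methylphenol
Product: 9 2-(hydroxymethyl)-4-methoxy-6-methylphenol
Conditions: 37% aq. CH2O (3 equiv), NaOH (1.1 equiv), H2O, N2, rt; AcOH to pH 6
Reagents that add atoms: formaldehyde, C=O
Why: Lederer–Manasse hydroxymethylation: under base 8 reacts through its phenolate at the only free ortho position (para is blocked by OMe), and room temperature stops the reaction at the saligenin.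

**Step 5**
Reactants: 7 ethyl (2Z,6E)-2,6,10-trimethylundeca-2,6,10-trienoate; 9 2-(hydroxymethyl)-4-methoxy-6-methylphenol
Product: 11 ethyl (2Z,6E)-9-[(2R)-6-methoxy-2,8-dimethyl-3,4-dihydro-2H-chromen-2-yl]-2,6-dimethylnona-2,6-dienoate, via o-quinone methide 10 (not isolated)
Conditions: IDPi (BINOL-derived imidodiphosphorimidate, 3,3′-Ar = 3,5-(CF3)2C6H3, N–SO2CF3 core; 5 mol%, the one enantiomer giving 2R), 5 Å MS, PhMe/CH2Cl2 4:1, −20 °C, 9 (1.5 equiv) added over 12 h; water is the only by-product
Reagents that add atoms: none
Why: Proposed new method: the strong, confined chiral Brønsted acid dehydrates 9 to the o-quinone methide 10, held as its O-protonated benzylic cation in a contact ion pair inside the chiral anion pocket; the terminal CH2 of the only 1,1-disubstituted alkene of 7 attacks the exocyclic methylene in a highly asynchronous inverse-demand oxa-[4+2] and the phenol oxygen closes onto the developing tertiary cation, forming C4–C3 and O1–C2 in one operation, while the pocket differentiates methyl from the long homoallyl chain on the prochiral alkene to give 2R; the trisubstituted alkene is too hindered and the enoate too electron-poor to compete, and −20 °C keeps olefin protonation slow; the closest known chemistry is chiral phosphoric acid and imidodiphosphate catalysed [4+2] cycloaddition of in-situ o-quinone methides with styrenes, enol ethers and tethered unactivated alkenes, whereas an intermolecular enantioselective reaction of a parent CH2 o-quinone methide with an unactivated 1,1-dialkyl alkene has not been shown.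

**Step 6**
Reactants: 11 ethyl (2Z,6E)-9-[(2R)-6-methoxy-2,8-dimethyl-3,4-dihydro-2H-chromen-2-yl]-2,6-dimethylnona-2,6-dienoate
Product: 12 (2Z,6E)-9-[(2R)-6-methoxy-2,8-dimethyl-3,4-dihydro-2H-chromen-2-yl]-2,6-dimethylnona-2,6-dienoic acid
Conditions: LiOH·H2O, THF/MeOH/H2O 3:1:1, 40 °C; then 1 M HCl to pH 3
Reagents that add atoms: lithium hydroxide, [Li+].[OH-]
Why: Saponification (acyl–oxygen cleavage) of the ethyl ester; mild hydroxide at 40 °C does not isomerise the (Z)-enoate and cannot affect the quaternary ether stereocentre or the aryl methyl ether.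

**Compound list**
1 | 4-bromo-2-methylbut-1-ene | C=C(C)CCBr | starting material
2 | methacrolein | C=C(C)C=O | starting material
3 | (3-methylbut-3-en-1-yl)magnesium bromide | C=C(C)CC[Mg]Br | intermediate
4 | rac-2,6-dimethylhepta-1,6-dien-3-ol | C=C(C)C(O)CCC(C)=C | intermediate
5 | rac-3-(ethenyloxy)-2,6-dimethylhepta-1,6-diene | C=COC(CCC(C)=C)C(C)=C | intermediate
6 | (4E)-4,8-dimethylnona-4,8-dienal | O=CCC/C(C)=C/CCC(C)=C | intermediate
7 | ethyl (2Z,6E)-2,6,10-trimethylundeca-2,6,10-trienoate | CCOC(=O)/C(C)=C\CC/C(C)=C/CCC(C)=C | intermediate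
8 | 4-methoxy-2-methylphenol | COc1ccc(O)c(C)c1 | starting material
9 | 2-(hydroxymethyl)-4-methoxy-6-methylphenol | COc1cc(C)c(O)c(CO)c1 | intermediate
10 | 4-methoxy-2-methyl-6-methylidenecyclohexa-2,4-dien-1-one | COC1=CC(=C)C(=O)C(C)=C1 | intermediate
11 | ethyl (2Z,6E)-9-[(2R)-6-methoxy-2,8-dimethyl-3,4-dihydro-2H-chromen-2-yl]-2,6-dimethylnona-2,6-dienoate | COc1cc(C)c2c(c1)CC[C@@](C)(CC/C=C(\C)CC/C=C(/C)C(=O)OCC)O2 | intermediate
12 | (2Z,6E)-9-[(2R)-6-methoxy-2,8-dimethyl-3,4-dihydro-2H-chromen-2-yl]-2,6-dimethylnona-2,6-dienoic acid | COc1cc(C)c2c(c1)CC[C@@](C)(CC/C=C(\C)CC/C=C(/C)C(=O)O)O2 | target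

**Totals**
Total step count: 6. Longest linear sequence: 5 (steps 1, 2, 3, 5, 6); step 4 is a one-step branch.

**Three steps most likely to fail**

Step 5 (the proposed new reaction). The risks are: self-oligomerisation of 10 outrunning the unactivated alkene; attack at the trisubstituted alkene or a second benzylation of the electron-rich product arene; and only modest Me/CH2 face discrimination. The fallback sets out from 7 and 9 and comes back at 11. It uses the known uncatalysed thermal o-quinone methide hetero-Diels–Alder of saligenins with simple 1,1-disubstituted alkenes: 9 is heated with 7 in o-xylene at 170 °C in a sealed tube to give racemic ethyl (2Z,6E)-9-(6-methoxy-2,8-dimethyl-3,4-dihydro-2H-chromen-2-yl)-2,6-dimethylnona-2,6-dienoate F1. Preparative chiral SFC on an amylose carbamate phase then gives 11, and the unwanted ethyl (2Z,6E)-9-[(2S)-6-methoxy-2,8-dimethyl-3,4-dihydro-2H-chromen-2-yl]-2,6-dimethylnona-2,6-dienoate F2 is set aside. This fallback gives up catalytic stereocontrol in favour of resolution.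

Step 2 (one-pot transvinylation and Claisen). The risks are an incomplete vinyl exchange equilibrium, mercury side reactions at the 1,1-disubstituted alkene, and loss of the volatile aldehyde. The fallback sets out from 4 and comes back at 6. A Johnson–Claisen rearrangement of 4 with triethyl orthoacetate and catalytic propionic acid at 140 °C gives ethyl (4E)-4,8-dimethylnona-4,8-dienoate F3 with the same E-selectivity. Reduction with DIBAL-H in CH2Cl2 at −78 °C then gives 6.

Step 4 (hydroxymethylation). The risks are over-condensation to the bis(hydroxyaryl)methane and air oxidation of the electron-rich phenolate. The fallback sets out from 8 and comes back at 9. Magnesium-mediated ortho-formylation (MgCl2, Et3N, paraformaldehyde, MeCN, reflux) gives 2-hydroxy-5-methoxy-3-methylbenzaldehyde F4. Reduction with NaBH4 in MeOH at 0 °C then gives 9.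

**Further compounds**
F1 | step 5 | rac-ethyl (2Z,6E)-9-(6-methoxy-2,8-dimethyl-3,4-dihydro-2H-chromen-2-yl)-2,6-dimethylnona-2,6-dienoate | COc1cc(C)c2c(c1)CCC(C)(CC/C=C(\C)CC/C=C(/C)C(=O)OCC)O2
F2 | step 5 | ethyl (2Z,6E)-9-[(2S)-6-methoxy-2,8-dimethyl-3,4-dihydro-2H-chromen-2-yl]-2,6-dimethylnona-2,6-dienoate | COc1cc(C)c2c(c1)CC[C@](C)(CC/C=C(\C)CC/C=C(/C)C(=O)OCC)O2
F3 | step 2 | ethyl (4E)-4,8-dimethylnona-4,8-dienoate | CCOC(=O)CC/C(C)=C/CCC(C)=C
F4 | step 4 | 2-hydroxy-5-methoxy-3-methylbenzaldehyde | COc1cc(C)c(O)c(C=O)c1
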